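No rate constant is given, so I read what I can from the theta and alpha runs, which differ in the charge of starting material.

the same everywhere: free catalyst 10 µM

| flask | starting material | second substrate | solid reagent | remark |
|---|---|---|---|---|
| theta | 6.7 mM | 10 mM | 18 mM | run made earlier |
| alpha | 15 mM | 10 mM | 18 mM | run made earlier |
| flask | 10 mM | 10.0 mM | 18.0 mM |  |

| run | time / min | target / % | starting material / % |
|---|---|---|---|
| theta | 1.33 | 0.5 | 100.2 |
| theta | 4.00 | 1.8 | 99.1 |
| theta | 6.00 | 1.5 | 99.0 |
| theta | 10.0 | 3.0 | 96.3 |
| theta | 15.0 | 6.1 | 94.0 |
| theta | 20.0 | 8.7 | 91.2 |
| theta | 25.0 | 12.6 | 87.7 |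
| alpha | 3.00 | 0.7 | 99.4 |
| alpha | 6.00 | 1.3 | 99.6 |
| alpha | 10.0 | 2.8 | 98.2 |
| alpha | 15.0 | 4.8 | 96.0 |
| alpha | 20.0 | 6.4 | 93.3 |
| alpha | 25.0 | 9.0 | 91.4 |

(scatter of a reading: 0.5 percentage points)

- solid reagent is a solid; its amount is given per volume of the solution
- at the start none of the solid reagent is in solution
- no earlier run changes the charge of free catalyst; that part of a forecast is a guess

1. apparent order in free catalyst when 5.0% of the starting material are converted (percent change of the rate of making target for one percent more free catalyst charged)

Both runs start slowly and then speed up, and none of the solid reagent is in solution at the start, so I take a supply from the solid to stand ahead of the catalysis. From 10.0 min to 25.0 min, a stretch that straddles 5.0% conversion in both runs, I reckon the fraction of the charge turned to target per minute: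

theta: 0.00640 min⁻¹
alpha: 0.00413 min⁻¹

Alpha, with the larger charge, turns a smaller fraction per minute than theta, whereas a rate proportional to the charge of starting material, with the other charges held equal as they are here, gives both runs the same fraction. So:

1 + ln(0.00413 min⁻¹ / 0.00640 min⁻¹) / ln(15 mM / 6.7 mM) = 0.458

This is my charge exponent: the percent change of the rate of making target for one percent more starting material charged. It is a reading, with each point good to 0.5 percentage points. I assume that the supply from the solid ignores both starting material and catalyst, and that both speed the use of what dissolves. For this flask I therefore guess an order in free catalyst of 0.458, since no run varies the catalyst.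

The forecast is higher than mine, at 0.75. It says “catalyst should behave like starting material, with an order near 0.5”, but also allows an order near 1.

The flask gives 0.41, lower than my 0.458.

    solid reagent ⇌ partner, rate k1*(cs1 - [partner]) while solid is left; crystals form when [partner] > cs1 (solubility = 5.10 mM, k = 3.66 × 10⁻⁴ s⁻¹)
    starting material + free catalyst ⇌ catalyst intermediate A (K = 12000 L mol⁻¹, k = 98.6 L mol⁻¹ s⁻¹)
    partner + catalyst intermediate B → free catalyst + second product (k = 110 L mol⁻¹ s⁻¹)
    partner + catalyst intermediate A → free catalyst + target (k = 477 L mol⁻¹ s⁻¹)
    second substrate + free catalyst ⇌ catalyst intermediate B (K = 2800 L mol⁻¹, k = 91.7 L mol⁻¹ s⁻¹)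

At 15.0 min in this flask, catalyst intermediate B, the main resting state, holds 68.4% of the catalyst, more than catalyst intermediate A at 23.0% or free catalyst at 8.56%. As a guess for twice the second substrate of this flask, I use the charge exponent with its sign turned, which gives a factor of 0.728 on the rate, and the run with that charge gives 0.702.

Readings and results are calculated with constants of no real substance, noise included.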